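(The readings come from a simulation with made-up constants; the scatter is artificial.)

The leftover of this flask is 45.0 mM: the reagent charge minus the substrate charge, that is, the reagent still unused once each substrate has taken one.

all flasks: substrate 15 mM

| charge | reagent | remark | time |
|---|---|---|---|
| winter | 60 mM | the very flask that is asked about, followed so far |  |
| autumn | 40 mM | run made earlier |  |
| flask | 60.0 mM |  | 5.0 h |

winter run (percent of the substrate charged)

| time / min | substrate / % | target / % |
|---|---|---|
| 5.00 | 0.2 | 54.9 |
| 15.0 | 0 | 90.4 |
| 25.0 | 0 | 97.4 |
| 40.0 | 0.8 | 100.6 |
| 50.0 | 0 | 99.9 |
| 80.0 | 0 | 99.7 |
| 90.0 | 0.2 | 100.6 |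

autumn run (percent of the substrate charged)

| time / h | substrate / % | target / % |
|---|---|---|
| 0.417 | 0 | 90.9 |
| 0.667 | 0.5 | 97.3 |
| 1.00 | 0 | 99.7 |
| 1.33 | 0 | 99.4 |
| 2.00 | 0.3 | 99.6 |
| 3.00 | 0 | 99.4 |
| 5.00 | 0 | 99.5 |

(each reading ± 0.5 percentage points)

- percent here means substrate units held: one idle adduct counts as two
- what is said of target includes idle adduct and crystals
- crystals is a solid; its amount is given per volume of the solution
- the numbers in the tables scatter by 0.5 percentage points (one standard deviation)
- candidate steps: substrate -> intermediate; substrate + target <-> idle adduct; crystals <-> target; reagent + intermediate -> target
- in an amount of target, one idle adduct counts as one target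
- the reaction counts as stopped when no species that holds the substrate changes by six tenths of a point or more over the second half of the time

1. why nothing more happens at 5.0 h, or that something still does (all of the substrate has reacted / it is still moving / the reagent has run out first)
2. share of the substrate used up at 5.0 h
3. target at 5.0 h, in percent of the substrate charged

The winter run is this same flask, followed to 90.0 min. In its first minutes substrate leaves faster than target arrives: at 5.00 min substrate reads 0.2 % and target 54.9 %. I take the 45.1 % by which target falls short as intermediate, the resting state, waiting for reagent.

In the middle, each intermediate consumed takes one reagent, so c(reagent) minus c(intermediate) stays at the leftover. The rate per intermediate, κ·c(reagent), therefore drifts, and ln[c(reagent)/c(intermediate)] climbs with slope κ times the leftover. Between 5.00 min and 15.0 min, with 9.60 % missing, the readings give κ = 3.20 /M/min. The autumn run, with a leftover of 25.0 mM, gives 3.14 /M/min from its first two readings.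

Towards the end of this flask the step becomes pseudo-first-order, at 0.144 /min, slower than the 0.192 /min of the start. The asked 5.0 h is 43.2 time constants of that tail, so I expect no measurable intermediate and target equal to the substrate charged.

The forecast says all of the substrate has reacted, with conversion 100 % and target 99.8 %; in its words, “the flask has long been finished, with all substrate converted to target”.

    substrate → intermediate (k = 2.60 /min)
    substrate + target ⇌ idle adduct, settled at all times (K = 33.0 /M)
    crystals ⇌ target, rate k3*(cs3 - [target]) while solid is left; crystals form when [target] > cs3 (solubility = 0.270 mM, k = 7.43 /min)
    reagent + intermediate → target (k = 3.20 /M/min)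

The flask gives target 100 % and conversion 100 %: all of the substrate has reacted. The tying up as idle adduct moves the target readings by 0.014 of the scatter, as a root mean square. Reagent stands at 75 % of its charge at 5.00 h, and the leftover as a share of the reagent charge is 75.0 %.

In the neighbour flask with 15 mM of reagent, 1.00 equiv, the leftover is 0 mM, so the tail has no time constant: the share of intermediate falls as the reciprocal of one plus κ·charge·time, which gives 6.50 %. The computed neighbour flask holds intermediate 6.50 % of the substrate charged, reagent 6.50 % of its own charge and target 93.5 % of the substrate charged at 5.00 h.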